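The cyclobutane (C8–C8′, C9–C9′) is cut last, into two molecules of one enantiopure dienyl lactone, so everything rests on the C5–C10 ring-fusion bond of that monomer. The key step is an auxiliary-controlled Diels–Alder reaction of an acyclic (Z)-2-silyloxy dienyne with an N-acryloyl oxazolidinone: in one operation it closes ring C, forms C5–C10 (and C6–C7) and sets the C5 methine and the quaternary, methyl-bearing C10. It exploits the 3,3,4-trisubstituted cyclohexanone pattern of ring C (C8 oxygen, quaternary C10, C5 carrying C4). The precursor is a seven-carbon silyl dienol ether with no ring. The cyclopropane (C1, C3) and cyclobutane (C8, C9) stereocentres are then relayed from C5/C10.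

Key step: step 4

Remark on numbering: lindenane numbering is used (cyclopropane C1–C2–C3 with C2 = CH2; ring B = C1, C10, C5, C4, C3; ring C = C5 to C10; lactone = C7, C8, O, C12, C11; C14 = methyl on C10; C15 = methylene on C4; primes = second half); α is the face of H5, β the face of C14.

Assumption: the target SMILES is read as the C2-symmetric head-to-head, cis-anti-cis [2+2] dimer of monomer 26, both new bonds lying on the α face of each ring C.

Step 1
Reactants: 1 (E)-4-methoxypent-3-en-2-one; 2 ethynylmagnesium bromide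
Product: 4 (3Z)-4-methylhex-3-en-5-yn-2-one, via bromomagnesium alkoxide 3 (not isolated)
Conditions: HC≡CMgBr, THF, 0 °C → rt; then 2 M HCl, THF, rt
Reagents that add atoms: water (O)
Why: 1,2-addition of the alkynyl Grignard reagent to the vinylogous ester and acid-mediated transposition (Stork–Danheiser sequence) should give the enynone, and acid equilibration should favour the Z isomer, in which the acetyl group is cis to the slim ethynyl group and not to the methyl group (allylic 1,3-strain).

Step 2
Reactants: 4 (3Z)-4-methylhex-3-en-5-yn-2-one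
Product: 6 triisopropyl{[(3Z)-4-methylhexa-1,3-dien-5-yn-2-yl]oxy}silane, via lithium dienolate 5 (not isolated)
Conditions: lithium diisopropylamide, THF, −78 °C; TIPSOTf, −78 → 0 °C
Reagents that add atoms: triisopropylsilyl trifluoromethanesulfonate (CC(C)[Si](OS(=O)(=O)C(F)(F)F)(C(C)C)C(C)C)
Why: kinetic deprotonation at the acetyl CH3 (faster than γ-deprotonation and than removal of the alkyne proton) followed by O-silylation should give the cross-conjugated 2-silyloxy diene with the C9=C10 geometry retained (silyl enol ether formation).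

Step 3
Reactants: 7 (4S)-4-benzyl-1,3-oxazolidin-2-one; 8 acryloyl chloride
Product: 10 (4S)-3-acryloyl-4-benzyl-1,3-oxazolidin-2-one, via bromomagnesium imidate 9 (not isolated)
Conditions: MeMgBr, THF, 0 °C; then 8, −78 → 0 °C
Reagents that add atoms: none
Why: N-acylation of the magnesium salt of the oxazolidinone at low temperature is the standard access to the acrylimide and should avoid polymerisation of the acryloyl unit.

Step 4
Reactants: 6 triisopropyl{[(3Z)-4-methylhexa-1,3-dien-5-yn-2-yl]oxy}silane; 10 (4S)-3-acryloyl-4-benzyl-1,3-oxazolidin-2-one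
Product: 11 (4S)-4-benzyl-3-{[(1R,2R)-2-ethynyl-2-methyl-4-(triisopropylsilyloxy)cyclohex-3-en-1-yl]carbonyl}-1,3-oxazolidin-2-one
Conditions: Et2AlCl (1.4 equiv), CH2Cl2, −78 → −30 °C
Reagents that add atoms: none
Why: Et2AlCl should bind both imide carbonyls of 10 and lock the acryloyl unit s-cis in a cationic chelate, which the 2-silyloxy diene attacks in an endo, normal-electron-demand [4+2] cycloaddition that is asynchronous (C6–C7 ahead of C5–C10). The closest known reaction type is the oxazolidinone-auxiliary Diels–Alder reaction of acrylimides with acyclic dienes promoted by dialkylaluminium chlorides. Ring C (six-membered) is closed by cycloaddition, its two new bonds being C6–C7 and C5–C10. C5 is controlled by the auxiliary, whose benzyl group shields the Cα re face so that the diene adds to the si face; C10 is controlled relative to C5 by the endo rule together with the Z geometry of the diene, which puts ethynyl inside and methyl outside, so that the acyl group ends cis to methyl and trans to ethynyl. The step needs regioselectivity, endo selectivity and reactivity at a fully substituted diene terminus: the 2-silyloxy group makes the CH2 terminus (C7) the nucleophilic end that bonds to the acrylimide β-carbon, and the inside substituent is the small, linear ethynyl group, which lets the diene reach the s-cis conformation.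

Step 5
Reactants: 11 Diels–Alder adduct (ethynyl imide)
Product: 12 (4S)-4-benzyl-3-{[(1R,2R)-2-ethenyl-2-methyl-4-(triisopropylsilyloxy)cyclohex-3-en-1-yl]carbonyl}-1,3-oxazolidin-2-one
Conditions: H2 (1 atm), Pd on CaCO3 poisoned with Pb(OAc)2, quinoline, EtOAc, rt
Reagents that add atoms: none
Why: semi-hydrogenation over the lead-poisoned palladium catalyst (Lindlar reduction) should stop at the C1=C2 vinyl group and leave the trisubstituted silyl enol ether and the imide untouched.

Step 6
Reactants: 12 vinyl silyl enol ether imide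
Product: 13 (4S)-4-benzyl-3-{[(7S,8R)-7-ethenyl-7-methyl-1,4-dioxaspiro[4.5]decan-8-yl]carbonyl}-1,3-oxazolidin-2-one
Conditions: HOCH2CH2OH, TsOH·H2O (cat.), CH2Cl2, rt
Reagents that add atoms: ethylene glycol (OCCO)
Why: protonation of the silyl enol ether at C9 gives an oxocarbenium ion at C8 that ethylene glycol should trap as the dioxolane with loss of silanol (acid-catalysed acetal exchange), which removes the nucleophilic C8=C9 bond before the carbenoid step.

Step 7
Reactants: 13 ketal imide
Product: 14 [(7S,8R)-7-ethenyl-7-methyl-1,4-dioxaspiro[4.5]decan-8-yl]methanol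
Conditions: LiBH4, H2O (1 equiv), Et2O/THF, 0 °C → rt
Reagents that add atoms: none
Why: LiBH4 should cleave the hindered imide reductively at the exocyclic carbonyl to the primary alcohol and return the auxiliary without touching C5.

Step 8
Reactants: 14 primary alcohol
Product: 15 (7S,8R)-7-ethenyl-7-methyl-1,4-dioxaspiro[4.5]decane-8-carbaldehyde
Conditions: nPr4N[RuO4] (cat.), N-methylmorpholine N-oxide, 4 Å molecular sieves, CH2Cl2, rt
Reagents that add atoms: none
Why: the Ley–Griffith oxidation is neutral and should give the α-branched aldehyde without epimerising C5.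

Step 9
Reactants: 15 aldehyde
Product: 16 (7S,8R)-7-ethenyl-7-methyl-8-[(2S)-oxiran-2-yl]-1,4-dioxaspiro[4.5]decane
Conditions: Me3S+ I−, n-BuLi, THF, −10 °C; then 15, −10 °C → rt
Reagents that add atoms: trimethylsulfonium iodide (C[S+](C)C.[I-])
Why: Corey–Chaykovsky methylene transfer should follow the Felkin–Anh model (ylide anti to the quaternary C10, passing the C5–H), which gives the (S)-epoxide whose oxygen at C4 will lie on the α face once ring B is closed.

Step 10
Reactants: 16 epoxide
Product: 18 8,8-(ethylenedioxy)-11,12,13,15-tetranorlindenan-4α-ol (H1, H3, H5 and 4-OH α; C2 and C14 β), via lithiated epoxide 17 (not isolated)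
Conditions: lithium 2,2,6,6-tetramethylpiperidide (from the amine and n-BuLi), t-BuOMe, 0 °C → rt
Reagents that add atoms: none
Why: the amide base removes the epoxide CH2 proton trans to the ring and the α-lithiated epoxide acts as a carbenoid that adds to the C1=C2 vinyl group with opening of the C3–O bond (intramolecular cyclopropanation of an unsaturated terminal epoxide), closing ring B and the cyclopropane; the alkene attacks C3 anti to the departing oxygen, so the cyclopropane CH2 ends trans to the C4 oxygen, on the β face syn to C14, which fixes C1 and C3.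

Step 11
Reactants: 18 tricyclic alcohol
Product: 19 8,8-(ethylenedioxy)-11,12,13,15-tetranorlindenan-4-one
Conditions: nPr4N[RuO4] (cat.), N-methylmorpholine N-oxide, 4 Å molecular sieves, CH2Cl2, rt
Reagents that add atoms: none
Why: Ley–Griffith oxidation of the cyclopropyl carbinol removes the temporary C4 stereocentre under neutral conditions that should not epimerise the trans ring fusion at C5.

Step 12
Reactants: 19 tricyclic ketone
Product: 20 8,8-(ethylenedioxy)-11,12,13-trinorlindena-4(15)-ene
Conditions: Ph3PCH3Br, KOtBu, THF, 0 °C → rt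
Reagents that add atoms: methyltriphenylphosphonium bromide (C[P+](c1ccccc1)(c1ccccc1)c1ccccc1.[Br-])
Why: Wittig methylenation of the cyclopropyl ketone installs C15, and the unstabilised ylide at low temperature should add faster than it enolises the ketone toward C5.

Step 13
Reactants: 20 methylene ketal
Product: 21 11,12,13-trinorlindena-4(15)-en-8-one
Conditions: PPTS, acetone/H2O, 50 °C
Reagents that add atoms: water (O)
Why: mild acid hydrolysis of the dioxolane should unveil the C8 ketone without protonating the exocyclic alkene next to the cyclopropane.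

Step 14
Reactants: 21 tricyclic ketone; 22 ethyl pyruvate
Product: 24 ethyl 11-hydroxy-8-oxolindena-4(15)-en-12-oate (epimers at C7 and C11), via lithium enolate 23 (not isolated)
Conditions: lithium diisopropylamide, THF, −78 °C; 22, −78 °C; AcOH
Reagents that add atoms: none
Why: kinetic deprotonation should occur at the unhindered C7 methylene and not at the neopentyl C9, and the enolate adds to the reactive keto group of the pyruvate (directed aldol addition); both new stereocentres are lost in the next step.

Step 15
Reactants: 24 aldol adduct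
Product: 26 lindena-4(15),7(11),8-trien-12,8-olide (chloranthalactone A), via alkylidene keto ester 25 (not isolated)
Conditions: TsOH·H2O (cat.), toluene, 90 °C, Dean–Stark
Reagents that add atoms: none
Why: acid-catalysed dehydration of the tertiary β-hydroxy ketone gives the C7=C11 alkylidene keto ester, which equilibrates to the Z isomer and is acylated on the oxygen of its C8=C9 enol with loss of ethanol (enol lactonisation) to give the dienyl butenolide.

Step 16
Reactants: 26 chloranthalactone A (two molecules)
Product: 27 target dimer CNP0265879.1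
Conditions: hν (Hg lamp, Pyrex filter), degassed hexane/CH2Cl2 (concentrated), rt
Reagents that add atoms: none
Why: [2+2] photodimerisation of the excited dienyl lactone at C8=C9 should proceed head-to-head through the 1,4-biradical formed by C9–C9′ bonding (each C8 radical is allylic and α-oxygenated), both partners reacting on the α face opposite C14 and the cyclopropane CH2 and in the anti arrangement, which sets C8, C9, C8′ and C9′ in the C2-symmetric cis-anti-cis cyclobutane.

Compound list
1 | (E)-4-methoxypent-3-en-2-one | CO/C(C)=C/C(C)=O | starting material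
2 | ethynylmagnesium bromide | C#C[Mg]Br | starting material
3 | bromomagnesium (E)-5-methoxy-3-methylhex-4-en-1-yn-3-olate (racemic) | C#CC(C)(O[Mg]Br)/C=C(\C)OC | intermediate
4 | (3Z)-4-methylhex-3-en-5-yn-2-one | CC(=O)/C=C(/C)C#C | intermediate
5 | lithium (3Z)-4-methylhexa-1,3-dien-5-yn-2-olate | [Li+].[O-]C(=C)/C=C(/C)C#C | intermediate
6 | triisopropyl{[(3Z)-4-methylhexa-1,3-dien-5-yn-2-yl]oxy}silane | C=C(O[Si](C(C)C)(C(C)C)C(C)C)/C=C(/C)C#C | intermediate
7 | (4S)-4-benzyl-1,3-oxazolidin-2-one | O=C1N[C@@H](Cc2ccccc2)CO1 | starting material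
8 | acryloyl chloride | C=CC(Cl)=O | starting material
9 | bromomagnesium salt of (4S)-4-benzyl-1,3-oxazolidin-2-one | Br[Mg]N1[C@@H](Cc2ccccc2)COC1=O | intermediate
10 | (4S)-3-acryloyl-4-benzyl-1,3-oxazolidin-2-one | C=CC(=O)N1[C@@H](Cc2ccccc2)COC1=O | intermediate
11 | (4S)-4-benzyl-3-{[(1R,2R)-2-ethynyl-2-methyl-4-(triisopropylsilyloxy)cyclohex-3-en-1-yl]carbonyl}-1,3-oxazolidin-2-one | C#C[C@]1(C)C=C(O[Si](C(C)C)(C(C)C)C(C)C)CC[C@H]1C(=O)N2[C@@H](Cc3ccccc3)COC2=O | intermediate
12 | (4S)-4-benzyl-3-{[(1R,2R)-2-ethenyl-2-methyl-4-(triisopropylsilyloxy)cyclohex-3-en-1-yl]carbonyl}-1,3-oxazolidin-2-one | C=C[C@]1(C)C=C(O[Si](C(C)C)(C(C)C)C(C)C)CC[C@H]1C(=O)N2[C@@H](Cc3ccccc3)COC2=O | intermediate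
13 | (4S)-4-benzyl-3-{[(7S,8R)-7-ethenyl-7-methyl-1,4-dioxaspiro[4.5]decan-8-yl]carbonyl}-1,3-oxazolidin-2-one | C=C[C@]1(C)CC2(OCCO2)CC[C@H]1C(=O)N3[C@@H](Cc4ccccc4)COC3=O | intermediate
14 | [(7S,8R)-7-ethenyl-7-methyl-1,4-dioxaspiro[4.5]decan-8-yl]methanol | C=C[C@]1(C)CC2(OCCO2)CC[C@H]1CO | intermediate
15 | (7S,8R)-7-ethenyl-7-methyl-1,4-dioxaspiro[4.5]decane-8-carbaldehyde | C=C[C@]1(C)CC2(OCCO2)CC[C@H]1C=O | intermediate
16 | (7S,8R)-7-ethenyl-7-methyl-8-[(2S)-oxiran-2-yl]-1,4-dioxaspiro[4.5]decane | C=C[C@]1(C)CC2(OCCO2)CC[C@H]1[C@H]3CO3 | intermediate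
17 | α-lithiated epoxide of 16 (lithium trans to the cyclohexyl group) | C=C[C@]1(C)CC2(OCCO2)CC[C@H]1[C@@H]3O[C@H]3[Li] | intermediate
18 | 8,8-(ethylenedioxy)-11,12,13,15-tetranorlindenan-4α-ol (H1, H3, H5, 4-OH α; C2, C14 β) | O[C@@H]1[C@H]2C[C@H]2[C@@]3(C)[C@H]1CCC4(OCCO4)C3 | intermediate
19 | 8,8-(ethylenedioxy)-11,12,13,15-tetranorlindenan-4-one | O=C1[C@H]2C[C@H]2[C@@]3(C)[C@H]1CCC4(OCCO4)C3 | intermediate
20 | 8,8-(ethylenedioxy)-11,12,13-trinorlindena-4(15)-ene | C=C1[C@H]2C[C@H]2[C@@]3(C)[C@H]1CCC4(OCCO4)C3 | intermediate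
21 | 11,12,13-trinorlindena-4(15)-en-8-one | C=C1[C@H]2C[C@H]2[C@@]3(C)[C@H]1CCC(=O)C3 | intermediate
22 | ethyl pyruvate | CCOC(=O)C(C)=O | starting material
23 | lithium C7=C8 enolate of 21 | C=C1[C@H]2C[C@H]2[C@@]3(C)[C@H]1CC=C([O-])C3.[Li+] | intermediate
24 | ethyl 11-hydroxy-8-oxolindena-4(15)-en-12-oate (epimers at C7 and C11) | C=C1[C@H]2C[C@H]2[C@@]3(C)[C@H]1CC(C(C)(O)C(=O)OCC)C(=O)C3 | intermediate
25 | ethyl (7(11)Z)-8-oxolindena-4(15),7(11)-dien-12-oate | C=C1[C@H]2C[C@H]2[C@@]3(C)[C@H]1C/C(=C(\C)C(=O)OCC)C(=O)C3 | intermediate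
26 | lindena-4(15),7(11),8-trien-12,8-olide (chloranthalactone A) | C=C1[C@H]2C[C@H]2[C@@]3(C)[C@H]1CC4=C(C)C(=O)OC4=C3 | intermediate
27 | head-to-head cis-anti-cis [2+2] dimer of 26 (CNP0265879.1) | C=C1[C@H]2C[C@H]2[C@@]2(C)[C@H]1CC1=C(C)C(=O)O[C@]13[C@H]2[C@H]1[C@@]2(C)[C@@H]4C[C@@H]4C(=C)[C@@H]2CC2=C(C)C(=O)O[C@@]213 | target

Total step count: 16. Longest linear sequence: 15 steps (steps 1, 2 and 4 to 16; step 3 prepares the dienophile).

Steps most likely to fail

Step 4. Ring closure at the fully substituted diene terminus may lag behind the first bond, so that the Lewis acid gives only the open-chain conjugate adduct or cleaves the silyl dienol ether, and endo or facial control may erode. The fallback replaces the Lewis-acid cycloaddition by an anionic double Michael annulation and sets out from enynone 4 and imide 10. The lithium dienolate 5 (lithium diisopropylamide, THF, −78 °C) is added to 10. Michael addition through its CH2 terminus gives the chelated Z imide enolate. On warming to 0 °C this should close onto the enone β-carbon (intramolecular Michael addition forming C5–C10) on the face away from the benzyl group, giving (4S)-4-benzyl-3-{[(1R,2R)-2-ethynyl-2-methyl-4-oxocyclohexyl]carbonyl}-1,3-oxazolidin-2-one F1. Semi-hydrogenation (H2, Pd on CaCO3 poisoned with Pb(OAc)2, quinoline) gives (4S)-4-benzyl-3-{[(1R,2S)-2-ethenyl-2-methyl-4-oxocyclohexyl]carbonyl}-1,3-oxazolidin-2-one F2. Ketalisation (ethylene glycol, TsOH·H2O, benzene, Dean–Stark) returns to the route at 13.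

Step 10. The lithium carbenoid may be consumed by 1,2-hydride shift, by attack of the amide base or by C–H insertion before it reaches the alkene, because closure builds a strained trans-fused ring B. Any C4 epimer carried over from step 9 would also close on the wrong face. The fallback uses ring-closing metathesis and hydroxyl-directed cyclopropanation and sets out from aldehyde 15.
- Vinylmagnesium bromide (THF, −78 °C) gives 1-[(7S,8R)-7-ethenyl-7-methyl-1,4-dioxaspiro[4.5]decan-8-yl]prop-2-en-1-ol F3; either C4 epimer serves.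
- Second-generation Grubbs catalyst (CH2Cl2, 40 °C) closes ring B as the trans-fused cyclopentenol with a C1=C3 double bond, 8,8-(ethylenedioxy)-2,11,12,13,15-pentanor-lindan-1(3)-en-4-ol F4.
- nPr4N[RuO4] with N-methylmorpholine N-oxide gives the corresponding ring B enone F5.
- NaBH4 with CeCl3·7H2O (MeOH, −78 °C, Luche reduction) should deliver hydride from the α face away from C14 and give the 4β-allylic alcohol F6.
- Et2Zn and CH2I2 (CH2Cl2, 0 °C, Simmons–Smith cyclopropanation) should deliver CH2 syn to the hydroxyl, on the β face, giving 8,8-(ethylenedioxy)-11,12,13,15-tetranorlindenan-4β-ol F7.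
- Oxidation with nPr4N[RuO4] and N-methylmorpholine N-oxide returns to the route at 19.

Step 15. Under hot acid the exocyclic C4=C15 alkene may migrate into ring B, or the adjacent cyclopropane may open through a cyclopropylcarbinyl cation. The E alkylidene ester may also fail to isomerise, so that lactonisation stalls. The fallback is a stepwise, non-acidic sequence and sets out from aldol adduct 24. Acetylation (Ac2O, DMAP, Et3N, CH2Cl2) gives ethyl 11-acetoxy-8-oxolindena-4(15)-en-12-oate F8. DBU (THF, rt) should eliminate acetate through the C8 enolate and give the alkylidene keto ester 25, now isolated. LiOH (THF/H2O, 0 °C) gives (7(11)Z)-8-oxolindena-4(15),7(11)-dien-12-oic acid F9. Ac2O with NaOAc (80 °C) should acylate the C8=C9 enol through the mixed anhydride (enol lactonisation) and return to the route at 26.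

Further compounds
F1 | step 4 | (4S)-4-benzyl-3-{[(1R,2R)-2-ethynyl-2-methyl-4-oxocyclohexyl]carbonyl}-1,3-oxazolidin-2-one | C#C[C@]1(C)CC(=O)CC[C@H]1C(=O)N2[C@@H](Cc3ccccc3)COC2=O
F2 | step 4 | (4S)-4-benzyl-3-{[(1R,2S)-2-ethenyl-2-methyl-4-oxocyclohexyl]carbonyl}-1,3-oxazolidin-2-one | C=C[C@]1(C)CC(=O)CC[C@H]1C(=O)N2[C@@H](Cc3ccccc3)COC2=O
F3 | step 10 | 1-[(7S,8R)-7-ethenyl-7-methyl-1,4-dioxaspiro[4.5]decan-8-yl]prop-2-en-1-ol (C4 epimers) | C=C[C@]1(C)CC2(OCCO2)CC[C@H]1C(O)C=C
F4 | step 10 | 8,8-(ethylenedioxy)-2,11,12,13,15-pentanor-lindan-1(3)-en-4-ol (trans-fused ring B cyclopentenol, C4 epimers) | OC1C=C[C@@]2(C)[C@H]1CCC3(OCCO3)C2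
F5 | step 10 | 8,8-(ethylenedioxy)-2,11,12,13,15-pentanor-lindan-1(3)-en-4-one | O=C1C=C[C@@]2(C)[C@H]1CCC3(OCCO3)C2
F6 | step 10 | 8,8-(ethylenedioxy)-2,11,12,13,15-pentanor-lindan-1(3)-en-4β-ol | O[C@H]1C=C[C@@]2(C)[C@H]1CCC3(OCCO3)C2
F7 | step 10 | 8,8-(ethylenedioxy)-11,12,13,15-tetranorlindenan-4β-ol | O[C@H]1[C@H]2C[C@H]2[C@@]3(C)[C@H]1CCC4(OCCO4)C3
F8 | step 15 | ethyl 11-acetoxy-8-oxolindena-4(15)-en-12-oate (epimers at C7 and C11) | C=C1[C@H]2C[C@H]2[C@@]3(C)[C@H]1CC(C(C)(OC(C)=O)C(=O)OCC)C(=O)C3
F9 | step 15 | (7(11)Z)-8-oxolindena-4(15),7(11)-dien-12-oic acid | C=C1[C@H]2C[C@H]2[C@@]3(C)[C@H]1C/C(=C(\C)C(=O)O)C(=O)C3
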